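**Retrosynthetic overview**

1. The hydroquinone is unmasked last. Both β,γ-unsaturated ketones come from α-selective allylbarium additions followed by oxidation: prenyl onto the aldehyde on cyclopentane C1, and the aryl-bearing (E)-allyl unit onto the lactol carbon two atoms from C2. (Numbering: C1 bears the acyl group, C2 the oxoalkyl chain, C3–C5 are CH2, C5 next to C1.)
2. The 1,5-dicarbonyl array around the cis-dimethyl quaternary pair C1/C2 is the ozonolysis product of a silyl enol ether of meso cis-1,5-dimethylbicyclo[3.3.0]octan-3-one. Enantioselective deprotonation of this meso ketone sets both quaternary centres at once.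
3. The diquinane comes from Li/NH3 opening of a tricyclo[3.3.0.0^{2,8}]octan-3-one, itself from an oxa-di-π-methane rearrangement of a bicyclo[2.2.2]oct-5-en-2-one.
4. Key disconnection: ring bonds C4–C5 and C2–C3 are made together by Diels–Alder addition of phenyl vinyl sulfone (ethylene equivalent, = C3–C4) to an o-quinone monoketal. The enabling feature is the unsubstituted C3–C4 ethano edge of the cyclopentane: C5, C1(Me) and C2(Me) map onto C2, C4 and C5 of a 4,5-dimethylcyclohexa-2,4-dienone, whose diene termini are C5 and C2 of the target ring.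
5. Ring order: arene (dearomatised) → bicyclo[2.2.2]octene (six-membered ring closed in the key step) → cyclopropane plus second five-membered ring (photorearrangement) → cyclopropane opened → cyclopentanone ring cleaved, leaving the target cyclopentane.

Key step: step 2

Remark: the lithium amide is used as whichever antipode removes the enantiotopic proton that leads to 12 (the sense of induction is to be established on the first run, and enantiomeric purity is raised if needed by crystallisation of 13 or 17); compounds 1, 5, 14, 19 and 22 are taken as commercial.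

**Route**

Step 1
Reactants: 1 2,3-dimethylanisole
Product: 4 2-methoxy-3,4-dimethylphenol, via aryllithium 2 (not isolated), via arylboronate 3 (not isolated)
Conditions: n-BuLi, TMEDA, Et2O, 0 °C to rt; B(OMe)3, −78 °C to rt; H2O2, aq. NaOH, 0 °C
Reagents that add atoms: hydrogen peroxide, OO
Why: Directed ortho-metalation places lithium at the only free position ortho to the methoxy group, and borylation/oxidation of the aryllithium installs the hydroxyl there; no stereocentre is formed.

Step 2
Reactants: 4 2-methoxy-3,4-dimethylphenol; 5 phenyl vinyl sulfone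
Product: 7 rac-3,3-dimethoxy-4,5-dimethyl-7-(phenylsulfonyl)bicyclo[2.2.2]oct-5-en-2-one, via o-quinone monoketal 6 (not isolated)
Conditions: PhI(OAc)2 (1.2 equiv), 5 (5 equiv), MeOH, 40 °C, slow addition of 4
Reagents that add atoms: methanol, CO
Why: PhI(OAc)2 oxidises the phenol to an aryloxy-iodane that methanol captures at the methoxy-bearing ortho carbon, giving the o-quinone monoketal 6, an electron-poor cisoid diene that adds phenyl vinyl sulfone in a concerted [4+2] cycloaddition. The closest known reaction type is the intermolecular Diels–Alder reaction of masked o-benzoquinones, generated in situ from 2-methoxyphenols, with acrylates, enones and related alkenes. One ring is closed: the new six-membered ring of the bicyclo[2.2.2]octenone forms by suprafacial intermolecular [4+2] addition across C2 and C5 of the dienone, so both new sigma bonds (later the C4–C5 and C2–C3 bonds of the cyclopentane) are made in the same event. The two bridgehead stereocentres are fixed relative to each other by the bicycle (racemate), and the sulfonyl-bearing carbon should follow the endo rule and the usual orientation next to the carbonyl-side bridgehead, but its configuration is irrelevant because the sulfone is removed in step 5. The selectivity that matters is cross-cycloaddition over dimerisation of 6, which the methyl groups on C4 and C5 of 6 should disfavour by encumbering the C4=C5 bond that acts as dienophile in dimerisation, helped by excess 5 and slow addition of 4. Phenyl vinyl sulfone serves as an ethylene equivalent, so the regiochemistry of its addition is also without consequence.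

Step 3
Reactants: 7 rac-3,3-dimethoxy-4,5-dimethyl-7-(phenylsulfonyl)bicyclo[2.2.2]oct-5-en-2-one
Product: 9 rac-4,5-dimethyl-7-(phenylsulfonyl)bicyclo[2.2.2]oct-5-en-2-one, via monomethoxy ketone 8 (not isolated)
Conditions: SmI2 (5 equiv), THF/MeOH, −78 °C to rt
Reagents that add atoms: none
Why: Reductive cleavage of α-alkoxy ketones by SmI2 (two single-electron transfers per C–O bond, samarium enolate protonated by MeOH) should remove both ketal methoxy groups in turn while sulfone, alkene and bridgehead centres stay untouched.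

Step 4
Reactants: 9 rac-4,5-dimethyl-7-(phenylsulfonyl)bicyclo[2.2.2]oct-5-en-2-one
Product: 10 rac-1,5-dimethyl-7-(phenylsulfonyl)tricyclo[3.3.0.0^{2,8}]octan-3-one
Conditions: hν (300 nm), acetone (solvent and triplet sensitiser), degassed, rt
Reagents that add atoms: none
Why: Triplet-sensitised oxa-di-π-methane rearrangement of the β,γ-unsaturated ketone (1,2-acyl shift, then bonding of the former α-bridgehead to the methyl-bearing alkene carbon) should give the cyclopropyl ketone, creating the second methyl-bearing quaternary carbon necessarily cis to the first because both sit on the ring fusion of the tricycle.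

Step 5
Reactants: 10 rac-1,5-dimethyl-7-(phenylsulfonyl)tricyclo[3.3.0.0^{2,8}]octan-3-one
Product: 11 cis-1,5-dimethylbicyclo[3.3.0]octan-3-one (meso)
Conditions: Li (6 equiv), NH3(l)/THF, −78 °C; solid NH4Cl
Reagents that add atoms: none
Why: In this dissolving-metal reduction the ketyl opens the cyclopropane bond that overlaps with the carbonyl π system (C2–C8) to give the lithium enolate of the cis-fused diquinane, which resists further reduction, and the alkyl phenyl sulfone is cleaved reductively in the same pot, so the racemic series converges on one meso ketone.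

Step 6
Reactants: 11 cis-1,5-dimethylbicyclo[3.3.0]octan-3-one (meso)
Product: 12 (1S,5R)-1,5-dimethyl-3-(trimethylsilyloxy)bicyclo[3.3.0]oct-2-ene
Conditions: C2-symmetric bis(1-phenylethyl)amine (the antipode that gives 12), n-BuLi, LiCl, THF, −78 °C; then 11 and TMSCl (internal quench), −100 °C
Reagents that add atoms: chlorotrimethylsilane, C[Si](C)(C)Cl
Why: Enantioselective deprotonation of a meso ketone by a chiral lithium amide with internal silyl quench differentiates the two enantiotopic α-methylene groups, which fixes the absolute configuration of both quaternary carbons in one event and marks the C2–C3 bond for cleavage.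

Step 7
Reactants: 12 (1S,5R)-1,5-dimethyl-3-(trimethylsilyloxy)bicyclo[3.3.0]oct-2-ene
Product: 13 2-[(1R,2R)-2-formyl-1,2-dimethylcyclopentyl]acetic acid
Conditions: O3, CH2Cl2, −78 °C; Me2S, −78 °C to rt; aqueous work-up
Reagents that add atoms: ozone, [O-][O+]=O
Why: Ozonolysis of the silyl enol ether should cleave C2=C3 to the aldehyde on the quaternary carbon and a silyl ester that hydrolyses on work-up, and the aldehyde has no α-hydrogen so neither stereocentre can epimerise.

Step 8
Reactants: 13 2-[(1R,2R)-2-formyl-1,2-dimethylcyclopentyl]acetic acid; 14 prenyl chloride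
Product: 17 (4aR,7aR)-4a,7a-dimethyl-1-(3-methylbut-2-en-1-yl)hexahydrocyclopenta[c]pyran-3(1H)-one, via prenylbarium chloride 15 (not isolated), via hydroxy acid 16 (not isolated)
Conditions: BaI2, lithium biphenylide (Li+ C12H10−, 2 equiv per Ba), THF, rt; 14, −78 °C; then 13 (0.33 equiv), −78 °C; aq. citric acid; PPTS (cat.), CH2Cl2, rt
Reagents that add atoms: none
Why: Allylbarium reagents add to aldehydes through their unsubstituted α-carbon, so prenylbarium chloride (one equivalent spent on the carboxylic acid) should give the linear homoallylic alcohol, which lactonises to the cis-fused δ-lactone; the new carbinol centre forms as an epimer mixture that is oxidised in step 16.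

Step 9
Reactants: 17 (4aR,7aR)-4a,7a-dimethyl-1-(3-methylbut-2-en-1-yl)hexahydrocyclopenta[c]pyran-3(1H)-one
Product: 18 (4aR,7aR)-4a,7a-dimethyl-1-(3-methylbut-2-en-1-yl)octahydrocyclopenta[c]pyran-3-ol
Conditions: i-Bu2AlH (1.1 equiv), CH2Cl2, −78 °C; aq. KNaC4H4O6 work-up
Reagents that add atoms: none
Why: Partial reduction of a lactone by i-Bu2AlH at −78 °C should stop at the lactol because the aluminium hemiacetal is stable at low temperature, and the trisubstituted alkene is inert.

Step 10
Reactants: 19 4-methoxy-2-methylphenol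
Product: 20 2-bromo-4-methoxy-6-methylphenol
Conditions: NBS, CH2Cl2, 0 °C
Reagents that add atoms: N-bromosuccinimide, BrN1C(=O)CCC1=O
Why: Electrophilic aromatic bromination is directed by the hydroxyl group to its only free ortho position, the para position being blocked by methoxy.

Step 11
Reactants: 20 2-bromo-4-methoxy-6-methylphenol
Product: 21 1-bromo-2,5-dimethoxy-3-methylbenzene
Conditions: MeI, K2CO3, acetone, reflux
Reagents that add atoms: iodomethane, CI
Why: Williamson ether synthesis on the phenoxide gives the hydroquinone dimethyl ether, which is inert to the organometallic steps that follow.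

Step 12
Reactants: 21 1-bromo-2,5-dimethoxy-3-methylbenzene; 22 2-methyl-2-vinyloxirane
Product: 24 (E)-4-(2,5-dimethoxy-3-methylphenyl)-2-methylbut-2-en-1-ol, via aryl Grignard reagent 23 (not isolated)
Conditions: Mg, THF, reflux; then CuI (10 mol %), 22, THF, −30 °C
Reagents that add atoms: none
Why: Copper-catalysed SN2' opening of the vinyl epoxide by the aryl Grignard reagent should give the 1,4-adduct, with the (E)-trisubstituted alkene as the expected major isomer from anti addition through the s-trans conformer.

Step 13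
Reactants: 24 (E)-4-(2,5-dimethoxy-3-methylphenyl)-2-methylbut-2-en-1-ol
Product: 26 (E)-1-(4-chloro-3-methylbut-2-en-1-yl)-2,5-dimethoxy-3-methylbenzene, via allylic mesylate 25 (not isolated)
Conditions: MsCl, LiCl, s-collidine, DMF, 0 °C
Reagents that add atoms: lithium chloride, [Li+].[Cl-]
Why: Mesylation followed by SN2 displacement with chloride converts the primary allylic alcohol into the chloride without allylic transposition and with the alkene geometry retained.

Step 14
Reactants: 18 (4aR,7aR)-4a,7a-dimethyl-1-(3-methylbut-2-en-1-yl)octahydrocyclopenta[c]pyran-3-ol; 26 (E)-1-(4-chloro-3-methylbut-2-en-1-yl)-2,5-dimethoxy-3-methylbenzene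
Product: 28 (E)-6-(2,5-dimethoxy-3-methylphenyl)-1-[(1R,2R)-2-(1-hydroxy-4-methylpent-3-en-1-yl)-1,2-dimethylcyclopentyl]-4-methylhex-4-en-2-ol, via allylbarium chloride 27 (not isolated)
Conditions: BaI2, lithium biphenylide (Li+ C12H10−, 2 equiv per Ba), THF, rt; 26, −78 °C; then 18 (0.4 equiv), −78 to −40 °C
Reagents that add atoms: none
Why: The allylbarium reagent formed at −78 °C should keep its (E) geometry and attack the aldehyde form of the lactol through its CH2 (α) carbon, one equivalent being spent on the lactol hydroxyl, in an α-selective allylbarium addition that gives the linear homoallylic alcohol as a carbinol epimer mixture destined for oxidation.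

Step 15
Reactants: 28 (E)-6-(2,5-dimethoxy-3-methylphenyl)-1-[(1R,2R)-2-(1-hydroxy-4-methylpent-3-en-1-yl)-1,2-dimethylcyclopentyl]-4-methylhex-4-en-2-ol
Product: 29 2-[(E)-5-hydroxy-6-[(1R,2R)-2-(1-hydroxy-4-methylpent-3-en-1-yl)-1,2-dimethylcyclopentyl]-3-methylhex-2-en-1-yl]-6-methylcyclohexa-2,5-diene-1,4-dione
Conditions: (NH4)2Ce(NO3)6 (2.5 equiv), MeCN/H2O, 0 °C, short contact time
Reagents that add atoms: water, O
Why: Oxidative demethylation of the hydroquinone dimethyl ether by (NH4)2Ce(NO3)6 should give the p-quinone (quinone oxygens from water), and it is run at the diol stage so that the acid-sensitive β,γ-unsaturated ketones are not yet present.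

Step 16
Reactants: 29 2-[(E)-5-hydroxy-6-[(1R,2R)-2-(1-hydroxy-4-methylpent-3-en-1-yl)-1,2-dimethylcyclopentyl]-3-methylhex-2-en-1-yl]-6-methylcyclohexa-2,5-diene-1,4-dione
Product: 30 2-[(E)-6-[(1R,2R)-1,2-dimethyl-2-(4-methylpent-3-enoyl)cyclopentyl]-3-methyl-5-oxohex-2-en-1-yl]-6-methylcyclohexa-2,5-diene-1,4-dione
Conditions: Dess–Martin periodinane (3 equiv), NaHCO3, CH2Cl2, 0 °C to rt
Reagents that add atoms: none
Why: Dess–Martin oxidation of both secondary alcohols under buffered, non-basic conditions should give the two β,γ-unsaturated ketones without moving either alkene into conjugation and without aldol closure of the 1,5-diketone.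

Step 17
Reactants: 30 2-[(E)-6-[(1R,2R)-1,2-dimethyl-2-(4-methylpent-3-enoyl)cyclopentyl]-3-methyl-5-oxohex-2-en-1-yl]-6-methylcyclohexa-2,5-diene-1,4-dione
Product: 31 (E)-6-(2,5-dihydroxy-3-methylphenyl)-1-[(1R,2R)-1,2-dimethyl-2-(4-methylpent-3-enoyl)cyclopentyl]-4-methylhex-4-en-2-one
Conditions: Na2S2O4, THF/H2O, rt, under argon
Reagents that add atoms: none
Why: Dithionite reduction of the quinone to the hydroquinone proceeds under neutral aqueous conditions that leave the ketones, the alkenes and both quaternary stereocentres untouched.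

**Compound list**

1 | 2,3-dimethylanisole | COc1cccc(C)c1C | starting material
2 | (2-methoxy-3,4-dimethylphenyl)lithium | [Li]c1ccc(C)c(C)c1OC | intermediate
3 | dimethyl (2-methoxy-3,4-dimethylphenyl)boronate | COB(OC)c1ccc(C)c(C)c1OC | intermediate
4 | 2-methoxy-3,4-dimethylphenol | COc1c(O)ccc(C)c1C | intermediate
5 | phenyl vinyl sulfone | C=CS(=O)(=O)c1ccccc1 | starting material
6 | 6,6-dimethoxy-4,5-dimethylcyclohexa-2,4-dien-1-one | COC1(OC)C(C)=C(C)C=CC1=O | intermediate
7 | rac-3,3-dimethoxy-4,5-dimethyl-7-(phenylsulfonyl)bicyclo[2.2.2]oct-5-en-2-one (sulfonyl on the bridge carbon next to the CH bridgehead, syn to the C5=C6 bond; racemic, one enantiomer drawn) | O=C1C(OC)(OC)[C@]2(C)C(C)=C[C@H]1[C@@H](S(=O)(=O)c1ccccc1)C2 | intermediate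
8 | rac-3-methoxy-4,5-dimethyl-7-(phenylsulfonyl)bicyclo[2.2.2]oct-5-en-2-one (epimers at C3) | O=C1C(OC)[C@]2(C)C(C)=C[C@H]1[C@@H](S(=O)(=O)c1ccccc1)C2 | intermediate
9 | rac-4,5-dimethyl-7-(phenylsulfonyl)bicyclo[2.2.2]oct-5-en-2-one | O=C1C[C@]2(C)C(C)=C[C@H]1[C@@H](S(=O)(=O)c1ccccc1)C2 | intermediate
10 | rac-1,5-dimethyl-7-(phenylsulfonyl)tricyclo[3.3.0.0^{2,8}]octan-3-one | O=C1C[C@@]2(C)C[C@H](S(=O)(=O)c3ccccc3)[C@H]3[C@@H]1[C@@]23C | intermediate
11 | cis-1,5-dimethylbicyclo[3.3.0]octan-3-one (meso) | C[C@@]12CCC[C@]1(C)CC(=O)C2 | intermediate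
12 | (1S,5R)-1,5-dimethyl-3-(trimethylsilyloxy)bicyclo[3.3.0]oct-2-ene | C[C@@]12CCC[C@]1(C)CC(O[Si](C)(C)C)=C2 | intermediate
13 | 2-[(1R,2R)-2-formyl-1,2-dimethylcyclopentyl]acetic acid | O=C[C@]1(C)CCC[C@]1(C)CC(=O)O | intermediate
14 | prenyl chloride (1-chloro-3-methylbut-2-ene) | CC(C)=CCCl | starting material
15 | prenylbarium chloride | CC(C)=CC[Ba]Cl | intermediate
16 | 2-[(1R,2R)-2-(1-hydroxy-4-methylpent-3-en-1-yl)-1,2-dimethylcyclopentyl]acetic acid (carbinol epimers) | CC(C)=CCC(O)[C@]1(C)CCC[C@]1(C)CC(=O)O | intermediate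
17 | (4aR,7aR)-4a,7a-dimethyl-1-(3-methylbut-2-en-1-yl)hexahydrocyclopenta[c]pyran-3(1H)-one (epimers at C1) | CC(C)=CCC1OC(=O)C[C@@]2(C)CCC[C@@]12C | intermediate
18 | (4aR,7aR)-4a,7a-dimethyl-1-(3-methylbut-2-en-1-yl)octahydrocyclopenta[c]pyran-3-ol (epimers at C1 and C3) | CC(C)=CCC1OC(O)C[C@@]2(C)CCC[C@@]12C | intermediate
19 | 4-methoxy-2-methylphenol | COc1ccc(O)c(C)c1 | starting material
20 | 2-bromo-4-methoxy-6-methylphenol | COc1cc(C)c(O)c(Br)c1 | intermediate
21 | 1-bromo-2,5-dimethoxy-3-methylbenzene | COc1cc(C)c(OC)c(Br)c1 | intermediate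
22 | 2-methyl-2-vinyloxirane | CC1(C=C)CO1 | starting material
23 | (2,5-dimethoxy-3-methylphenyl)magnesium bromide | COc1cc(C)c(OC)c([Mg]Br)c1 | intermediate
24 | (E)-4-(2,5-dimethoxy-3-methylphenyl)-2-methylbut-2-en-1-ol | OC/C(C)=C/Cc1cc(OC)cc(C)c1OC | intermediate
25 | (E)-4-(2,5-dimethoxy-3-methylphenyl)-2-methylbut-2-en-1-yl methanesulfonate | CS(=O)(=O)OC/C(C)=C/Cc1cc(OC)cc(C)c1OC | intermediate
26 | (E)-1-(4-chloro-3-methylbut-2-en-1-yl)-2,5-dimethoxy-3-methylbenzene | ClC/C(C)=C/Cc1cc(OC)cc(C)c1OC | intermediate
27 | [(E)-4-(2,5-dimethoxy-3-methylphenyl)-2-methylbut-2-en-1-yl]barium chloride | Cl[Ba]C/C(C)=C/Cc1cc(OC)cc(C)c1OC | intermediate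
28 | (E)-6-(2,5-dimethoxy-3-methylphenyl)-1-[(1R,2R)-2-(1-hydroxy-4-methylpent-3-en-1-yl)-1,2-dimethylcyclopentyl]-4-methylhex-4-en-2-ol (carbinol epimers) | CC(C)=CCC(O)[C@]1(C)CCC[C@]1(C)CC(O)C/C(C)=C/Cc1cc(OC)cc(C)c1OC | intermediate
29 | 2-[(E)-5-hydroxy-6-[(1R,2R)-2-(1-hydroxy-4-methylpent-3-en-1-yl)-1,2-dimethylcyclopentyl]-3-methylhex-2-en-1-yl]-6-methylcyclohexa-2,5-diene-1,4-dione (carbinol epimers) | CC(C)=CCC(O)[C@]1(C)CCC[C@]1(C)CC(O)C/C(C)=C/CC1=CC(=O)C=C(C)C1=O | intermediate
30 | 2-[(E)-6-[(1R,2R)-1,2-dimethyl-2-(4-methylpent-3-enoyl)cyclopentyl]-3-methyl-5-oxohex-2-en-1-yl]-6-methylcyclohexa-2,5-diene-1,4-dione | CC(C)=CCC(=O)[C@]1(C)CCC[C@]1(C)CC(=O)C/C(C)=C/CC1=CC(=O)C=C(C)C1=O | intermediate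
31 | (E)-6-(2,5-dihydroxy-3-methylphenyl)-1-[(1R,2R)-1,2-dimethyl-2-(4-methylpent-3-enoyl)cyclopentyl]-4-methylhex-4-en-2-one | CC(C)=CCC(=O)[C@]1(C)CCC[C@]1(C)CC(=O)C/C(C)=C/Cc1cc(O)cc(C)c1O | target

**Step count**

Total: 17 steps. Longest linear sequence: 13 steps (steps 1–9, then 14–17); the aryl fragment takes steps 10–13.

**Steps most likely to fail, with fallbacks**

Step 2. The cross-cycloaddition may be outrun by dimerisation or decomposition of the monoketal: an electron-poor diene meets an electron-poor dienophile, and the bond to the methyl-bearing diene terminus next to the ketal carbon is sterically congested. The fallback inverts the electronic demand. It sets out from 4, which is oxidised under the same conditions in the presence of phenyl vinyl sulfide, an electron-rich ethylene equivalent of the kind that masked o-benzoquinones accept readily. This should give rac-3,3-dimethoxy-4,5-dimethyl-7-(phenylsulfanyl)bicyclo[2.2.2]oct-5-en-2-one F1. Chemoselective oxidation at sulfur (H2O2, catalytic (NH4)6Mo7O24, EtOH, 0 °C) leaves the trisubstituted alkene alone and returns to the route at 7.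

Step 6. Discrimination between the enantiotopic α-methylene groups may be poor, or deprotonation slow, because both flank quaternary carbons; the result would be low enantiomeric purity. The fallback replaces chiral-base chemistry by an oxidative desymmetrisation. It sets out from 11, which undergoes an enzymatic Baeyer–Villiger oxidation (a cyclopentanone monooxygenase, whole cells, O2; enantiocomplementary enzymes can be screened). Oxygen is inserted on one enantiotopic side to give (4aR,7aR)-4a,7a-dimethylhexahydrocyclopenta[c]pyran-3(1H)-one F2. Saponification with LiOH gives lithium 2-[(1R,2R)-2-(hydroxymethyl)-1,2-dimethylcyclopentyl]acetate F3. Oxidation of its neopentyl primary alcohol with TEMPO/NaOCl/KBr in buffered two-phase medium, followed by acidification, returns to the route at 13.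

Step 14. Opening of the barium lactolate to the reactive aldehyde may be slow at −78 °C, and warming to force it may erode the α-regioselectivity and the (E) geometry of the allylbarium reagent, while one equivalent of the fragment is lost to the hydroxyl proton. The fallback enforces α-attack with a sulfone and uses the lactone instead of the lactol. It sets out from 26 and 17. Chloride 26 and PhSO2Na in DMF give (E)-1-[4-(phenylsulfonyl)-3-methylbut-2-en-1-yl]-2,5-dimethoxy-3-methylbenzene F4. Its α-sulfonyl carbanion (n-BuLi, 2 equiv, THF, −78 °C) is acylated by lactone 17 to give the δ-hydroxy β-keto sulfone 1-[(1R,2R)-2-(1-hydroxy-4-methylpent-3-en-1-yl)-1,2-dimethylcyclopentyl]-6-(2,5-dimethoxy-3-methylphenyl)-4-methyl-3-(phenylsulfonyl)hex-4-en-2-one F5. Reductive desulfonylation with aluminium amalgam, Al(Hg), in aqueous THF gives the hydroxy ketone (E)-1-[(1R,2R)-2-(1-hydroxy-4-methylpent-3-en-1-yl)-1,2-dimethylcyclopentyl]-6-(2,5-dimethoxy-3-methylphenyl)-4-methylhex-4-en-2-one F6. NaBH4 reduction of F6 returns to the route at 28, so the arene is still oxidised before the ketones are unveiled.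

Further compounds
F1 | step 2 | rac-3,3-dimethoxy-4,5-dimethyl-7-(phenylsulfanyl)bicyclo[2.2.2]oct-5-en-2-one | O=C1C(OC)(OC)[C@]2(C)C(C)=C[C@H]1[C@@H](Sc1ccccc1)C2
F2 | step 6 | (4aR,7aR)-4a,7a-dimethylhexahydrocyclopenta[c]pyran-3(1H)-one | C1OC(=O)C[C@@]2(C)CCC[C@@]12C
F3 | step 6 | lithium 2-[(1R,2R)-2-(hydroxymethyl)-1,2-dimethylcyclopentyl]acetate | [Li+].OC[C@]1(C)CCC[C@]1(C)CC(=O)[O-]
F4 | step 14 | (E)-1-[4-(phenylsulfonyl)-3-methylbut-2-en-1-yl]-2,5-dimethoxy-3-methylbenzene | O=S(=O)(C/C(C)=C/Cc1cc(OC)cc(C)c1OC)c1ccccc1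
F5 | step 14 | 1-[(1R,2R)-2-(1-hydroxy-4-methylpent-3-en-1-yl)-1,2-dimethylcyclopentyl]-6-(2,5-dimethoxy-3-methylphenyl)-4-methyl-3-(phenylsulfonyl)hex-4-en-2-one | CC(C)=CCC(O)[C@]1(C)CCC[C@]1(C)CC(=O)C(S(=O)(=O)c1ccccc1)/C(C)=C/Cc1cc(OC)cc(C)c1OC
F6 | step 14 | (E)-1-[(1R,2R)-2-(1-hydroxy-4-methylpent-3-en-1-yl)-1,2-dimethylcyclopentyl]-6-(2,5-dimethoxy-3-methylphenyl)-4-methylhex-4-en-2-one | CC(C)=CCC(O)[C@]1(C)CCC[C@]1(C)CC(=O)C/C(C)=C/Cc1cc(OC)cc(C)c1OC
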